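| setting | violet | green | red | teal | ochre |
|---|---|---|---|---|---|
| substrate | 200 mM | 120 mM | 200 mM | 200 mM | 200 mM |
| coupling partner | 240 mM | 160 mM | 720 mM | 240 mM | 240 mM |
| target |  |  |  | 100 mM |  |
| time |  |  |  |  | 99 min |

| run | time / min | [target] / mM |
|---|---|---|
| violet run | 1.3 | 14.4 |
| violet run | 2.5 | 24.5 |
| violet run | 4.8 | 36.6 |
| violet run | 9.1 | 56.3 |
| violet run | 17 | 78.5 |
| violet run | 33 | 104.0 |
| green run | 1.3 | 3.2 |
| green run | 2.5 | 7.1 |
| green run | 4.8 | 12.4 |
| green run | 9.1 | 22.0 |
| green run | 17 | 34.0 |
| green run | 33 | 46.7 |
| red run | 1.3 | 67.8 |
| red run | 2.5 | 106.4 |
| red run | 4.8 | 144.9 |
| red run | 9.1 | 173.8 |
| red run | 17 | 189.4 |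
| red run | 33 | 197.9 |
| teal run | 1.3 | 112.7 |
| teal run | 2.5 | 122.6 |
| teal run | 4.8 | 138.0 |
| teal run | 9.1 | 155.4 |
| teal run | 17 | 179.4 |
| teal run | 33 | 202.1 |

(readings scatter by 1 mM)

- Overall: substrate + coupling partner -> target.
- Constant volume, constant temperature.
- Readings of a species count what is bound in complexes too.
- "The second partner" is coupling partner.
- An order is taken over about fifteen percent of the charge, up and down.

- the power of [substrate] that the first rate follows, about the charge of the violet run; measure it at two percent of substrate made into target (one fixed amount of target, the same in the runs compared)
- the power of [coupling partner] that the first rate follows, about the charge of the violet run; measure it at two percent of substrate made into target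
- the green run starts with 80.0 mM less of substrate and of coupling partner than the violet run, and with no target. Compared where both hold the same amount of substrate, once fifteen percent of what the green run was charged with has turned into target, is the green run faster, slower or alike (within a tenth)?
- target in the ochre run at 99 min, as a share of the substrate charged

I start with a balance. Substrate is charged in the smaller amount in the violet run, which makes it the limiting reagent, and each target made takes one substrate and one coupling partner overall. While that main step runs by itself, the gap between the two stays fixed. I call this gap the spare partner, 40.0 mM in the violet run: coupling partner minus substrate.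

With the main step by itself, the green run has the same spare, 40.0 mM, and its charge is what the violet run holds once 80.0 mM of substrate has turned. From that point the two runs should climb alike. A fit of the main step to these runs puts the ochre run at 73.7%.

The readings part from that. I add one process here, a quiet loss of partner. The green run gains 2.23 mM min⁻¹ between 4.8 min and 9.1 min. The violet run gains 1.59 mM min⁻¹ between 17 min and 33 min, which is slower, although its stretch starts with more substrate. As read from these scattered readings, that is a rate ratio of 1.40. My reading is that partner leaves the balance as time passes, so the spare shrinks, and the violet stretch lies later than the green one.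

For the ochre run I treat this as a slowing by that ratio. I assume that the amounts are nearly equal and that the rate goes roughly as the cube of what remains. What remains then falls roughly as one over the root of the time, so the remainder grows by the root of the ratio. My number drops to 68.8%.

Then comes the rest. Less its added target, the teal run reads 38.0 mM at 4.8 min, beside 36.6 mM in the violet run, so my number stays.

The forecast gives 1.3 for substrate, 1.7 for partner, faster for the green run, and 71% for the ochre run, within 62% to 80%, on the ground that “violet has lost activity”. My 68.8% lies below its value.

The flask gives 0.74 for substrate, 1.9 for partner, faster for the green run, and 64.7% for the ochre run.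

    substrate + 2 coupling partner → target + coupling partner (1.536 L² mol⁻² min⁻¹)
    2 coupling partner → lost reagent (0.04296 L mol⁻¹ min⁻¹)
    substrate + coupling partner ⇌ idle substrate-reagent adduct, settled at all times (1.110 L mol⁻¹)

At 99 min the ochre run holds 70.6 mM of substrate unturned, and an intact spare of 40.0 mM would put 111 mM of partner beside it. The path that turns partner into lost reagent eats into that spare: with the path removed, the ochre run reaches 80.9% instead of 64.7%. The green run shows the same balance, because with the path removed its equal spare gives a rate 1.0 times the violet rate at equal substrate, and with the path the ratio is 1.7.

The runs are simulated with constants of no real substance; noise was put on by code.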